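The ring-opening disconnection at C1–C2 and the ring-fusion bond C5–C10 (labdane numbering) unzips both rings into an acyclic 1,7,9-decatriene. One thermal intramolecular Diels–Alder reaction of a 2-silyloxy-3-methyl diene (C2=C3–C4=C5) with an isopropenyl group (C1=C10) closes rings A and B and sets the trans fusion at C5 and the quaternary C10. It exploits the fact that C10 carries only the C20 methyl and the unsubstituted C1 methylene, and that the ring B substituents at C7, C8 and C9 sit on the tether, where they steer the closure by allylic strain. The triene comes from geraniol, ethyl pyruvate and ethyl tiglate; the enol ether later delivers the C4 gem-dimethyl group.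

Key step: step 9

Remark: labdane numbering (C1–C20) is used for all intermediates, open-chain ones included; β denotes the face of the C10 methyl group.

Step 1
Reactants: 1 geraniol; 2 4-methoxybenzyl chloride
Product: 4 geranyl 4-methoxybenzyl (PMB) ether, via sodium geranoxide 3 (not isolated)
Conditions: NaH, THF–DMF, 0 °C; then 2, n-Bu4NI (cat.), 0 °C → rt
Reagents that add atoms: 4-methoxybenzyl chloride, COc1ccc(CCl)cc1
Why: Williamson ether synthesis on the primary allylic alkoxide; no stereocentre is created and the 2E alkene is not touched.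

Step 2
Reactants: 4 geranyl PMB ether; 5 ethyl pyruvate
Product: 6 ethyl (2R,3R,6E)-2-hydroxy-8-[(4-methoxybenzyl)oxy]-2,6-dimethyl-3-(prop-1-en-2-yl)oct-6-enoate
Conditions: [Cu((R,R)-t-Bu-box)](SbF6)2 (10 mol%; t-Bu-box = 2,2'-(propane-2,2-diyl)bis[(4R)-4-tert-butyl-4,5-dihydro-1,3-oxazole]), CH2Cl2, 25–40 °C
Reagents that add atoms: ethyl pyruvate, CCOC(=O)C(C)=O
Why: Catalytic enantioselective carbonyl-ene reaction in which the chelated keto group attacks C9 of the electron-richer distal alkene (C13=C14 is deactivated by its allylic ether) and takes hydrogen from the methyl group syn to H-9, so the gem-dimethyl terminus becomes the C10=C1 isopropenyl group; C8 should be set by attack on the exposed Re face of the ketone in the square-planar divalent-copper chelate, and C9 by a chair-like ene transition state with the ester anti to the migrating hydrogen and the C11 chain equatorial (O8 and C11 anti).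

Step 3
Reactants: 6 ene adduct; 7 triethylsilyl trifluoromethanesulfonate
Product: 8 ethyl (2R,3R,6E)-8-[(4-methoxybenzyl)oxy]-2,6-dimethyl-3-(prop-1-en-2-yl)-2-[(triethylsilyl)oxy]oct-6-enoate
Conditions: Et3SiOTf, 2,6-lutidine, CH2Cl2, −78 → 0 °C
Reagents that add atoms: triethylsilyl trifluoromethanesulfonate, CC[Si](CC)(CC)OS(=O)(=O)C(F)(F)F
Why: Silylation of the hindered tertiary alcohol with a silyl triflate and a non-nucleophilic base; the bulky, non-chelating ether later enforces Felkin–Anh control in step 6, and no stereocentre changes.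

Step 4
Reactants: 8 silyl ether ester
Product: 9 (2R,3R,6E)-8-[(4-methoxybenzyl)oxy]-2,6-dimethyl-3-(prop-1-en-2-yl)-2-[(triethylsilyl)oxy]oct-6-enal
Conditions: i-Bu2AlH (1.1 equiv), CH2Cl2, −78 °C; MeOH, then aq. KNaC4H4O6 (potassium sodium tartrate)
Reagents that add atoms: none
Why: Partial reduction of the ester, whose tetrahedral aluminium alkoxide is stable at −78 °C and collapses to the aldehyde only on work-up; the quaternary C8 cannot epimerise.

Step 5
Reactants: 10 ethyl tiglate; 11 tert-butyldimethylsilyl chloride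
Product: 13 tert-butyl[(1-ethoxy-2-methylbuta-1,3-dien-1-yl)oxy]dimethylsilane, via lithium dienolate 12 (not isolated)
Conditions: LiN(i-Pr)2, THF–DMPU, −78 °C; then t-BuMe2SiCl, −78 °C → rt
Reagents that add atoms: tert-butyldimethylsilyl chloride, CC(C)(C)[Si](C)(C)Cl
Why: γ-Deprotonation of the enoate and O-silylation of the extended enolate gives the vinylketene silyl acetal needed for the vinylogous aldol reaction; no stereocentre is involved.

Step 6
Reactants: 9 aldehyde; 13 vinylketene silyl acetal
Product: 14 ethyl (2E,5S,6R,7R,10E)-5-hydroxy-12-[(4-methoxybenzyl)oxy]-2,6,10-trimethyl-7-(prop-1-en-2-yl)-6-[(triethylsilyl)oxy]dodeca-2,10-dienoate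
Conditions: BF3·OEt2, CH2Cl2–Et2O, −78 °C; aq. NaHCO3
Reagents that add atoms: vinylketene silyl acetal 13, C=CC(C)=C(OCC)O[Si](C)(C)C(C)(C)C
Why: Vinylogous Mukaiyama aldol reaction in which the γ-carbon of the dienolate (the α-carbon is blocked by its methyl group) adds to the BF3-activated aldehyde to give the E-enoate; C7 is set by Felkin–Anh (polar, non-chelated) attack anti to the C8–OSiEt3 bond, which should give the 7,8-anti (7S) alcohol.

Step 7
Reactants: 14 hydroxy enoate; 15 N,O-dimethylhydroxylamine hydrochloride; 16 methylmagnesium chloride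
Product: 18 (3E,6S,7R,8R,11E)-6-hydroxy-13-[(4-methoxybenzyl)oxy]-3,7,11-trimethyl-8-(prop-1-en-2-yl)-7-[(triethylsilyl)oxy]trideca-3,11-dien-2-one, via Weinreb amide 17 (not isolated)
Conditions: MeNH(OMe)·HCl, i-PrMgCl, THF, −20 → 0 °C; then MeMgCl, 0 °C → rt; aq. NH4Cl
Reagents that add atoms: methylmagnesium chloride, C[Mg]Cl
Why: One-pot Weinreb amide formation by the magnesium amide followed by Grignard addition, which stops at the ketone because the chelated tetrahedral intermediate survives until work-up; the E alkene and the three stereocentres are not affected.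

Step 8
Reactants: 18 hydroxy enone; 19 trimethylsilyl trifluoromethanesulfonate
Product: 20 (3E,6S,7R,8R,11E)-13-[(4-methoxybenzyl)oxy]-3,7,11-trimethyl-8-(prop-1-en-2-yl)-7-[(triethylsilyl)oxy]-2,6-bis[(trimethylsilyl)oxy]trideca-1,3,11-triene
Conditions: Me3SiOTf, Et3N, Et2O, 0 °C
Reagents that add atoms: trimethylsilyl trifluoromethanesulfonate, C[Si](C)(C)OS(=O)(=O)C(F)(F)F
Why: Soft enolisation of the methyl ketone on its α'-methyl group (faster than γ-deprotonation) gives the cross-conjugated 2-silyloxy diene while the secondary alcohol is silylated in the same operation; no stereocentre is formed.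

Step 9
Reactants: 20 triene
Product: 21 trans-fused adduct: ring A with C3(OSiMe3)=C4(CH3), ring B with 7β-OSiMe3, 8β-OSiEt3/8α-CH3, 9β side chain (PMB ether), 10β-CH3 and 5α-H
Conditions: toluene (0.01 M), 2,6-di-tert-butyl-4-methylphenol (cat.), N,O-bis(trimethylsilyl)acetamide (0.1 equiv), sealed vessel, 190 °C
Reagents that add atoms: none
Why: Concerted, suprafacial [4π+2π] cycloaddition (type 1 intramolecular Diels–Alder reaction of a 1,7,9-decatriene) between the s-cis-biased 2-silyloxy-3-methyl diene C2=C3–C4=C5 and the isopropenyl dienophile C1=C10, forming C1–C2 and C5–C10 in one operation; the closest known reaction type is the thermal intramolecular Diels–Alder reaction of unactivated decatrienes that gives angularly methylated octalins. Ring A (C1–C5, C10) closes as the new cyclohexene of the [4+2] event, and ring B (C5–C10) closes through the same C5–C10 bond as a six-membered tether ring in a chair-like, tether-exo (anti) arrangement, the mode that leads to trans fusion. C10 is controlled by C9: allylic 1,3-strain keeps the C9–H bond eclipsed with C10=C1, so the diene tethered through C8 reaches only the face that places the C10 methyl anti to H-9 (10β-CH3 with 9β side chain). C5 is controlled by the chair tether, in which 7-OSiMe3, 8-CH3 and the C9 chain are equatorial, and by allylic strain between the C4 methyl (cis to C6) and C7, which holds C4 equatorial and H-5 axial (5α). The step needs trans over cis fusion and reaction at the isopropenyl group, not at C13=C14: both cis transition states must eclipse either C8 with C10=C1 or C7 with C5=C4, and the side-chain alkene could react only through a medium ring. The quaternary C8 should accelerate the closure, and C3/C4 stay a silyl enol ether for step 10.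

Step 10
Reactants: 21 adduct; 22 methyllithium; 23 iodomethane
Product: 26 15-[(4-methoxybenzyl)oxy]-7β,8β-dihydroxylabd-13E-en-3-one, via lithium enolate 24 (not isolated), via bis-silyl ketone 25 (not isolated)
Conditions: MeLi, THF, 0 °C → rt; then MeI, −78 → 0 °C; then 1 M HCl, THF–MeOH, rt
Reagents that add atoms: iodomethane, CI
Why: Regiospecific enolate alkylation in which MeLi cleaves the enol O–Si bond to the tetrasubstituted lithium enolate, which is C-methylated at C4 to give the gem-dimethyl group (C4 is not stereogenic); acid then removes both O-silyl groups, so any earlier silyl migration between O7 and O8 is without consequence.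

Step 11
Reactants: 26 keto diol; 27 hydrazine hydrate
Product: 29 15-[(4-methoxybenzyl)oxy]labd-13E-ene-7β,8β-diol, via hydrazone 28 (not isolated)
Conditions: N2H4·H2O, KOH, diethylene glycol, 130 °C; then 200 °C with removal of water
Reagents that add atoms: none
Why: Wolff–Kishner reduction (Huang–Minlon modification) of the C3 ketone through its hydrazone; the flanking C4 is quaternary, so no stereocentre can epimerise, and the diol, ether and alkene should tolerate hot base.

Step 12
Reactants: 29 diol; 30 acetic anhydride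
Product: 31 7β-acetoxy-15-[(4-methoxybenzyl)oxy]labd-13E-en-8β-ol
Conditions: Ac2O, pyridine, 4-(dimethylamino)pyridine (cat.), CH2Cl2, 0 °C → rt
Reagents that add atoms: acetic anhydride, CC(=O)OC(C)=O
Why: Nucleophile-catalysed acylation discriminates the equatorial secondary 7β-alcohol from the axial tertiary 8β-alcohol, which should not react under these conditions; configuration at C7 is retained.

Step 13
Reactants: 31 acetate PMB ether
Product: 32 7β-acetoxylabd-13E-ene-8β,15-diol (target)
Conditions: DDQ, CH2Cl2–pH 7 phosphate buffer, 0 °C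
Reagents that add atoms: none
Why: Oxidative cleavage of the electron-rich 4-methoxybenzyl ether (hydride abstraction by DDQ, then hydrolysis of the oxocarbenium ion) leaves the acetate, the tertiary alcohol and the alkene untouched.

Compound list
1 | geraniol, (2E)-3,7-dimethylocta-2,6-dien-1-ol | CC(C)=CCC/C(C)=C/CO | starting material
2 | 4-methoxybenzyl chloride | COc1ccc(CCl)cc1 | starting material
3 | sodium geranoxide | CC(C)=CCC/C(C)=C/C[O-].[Na+] | intermediate
4 | geranyl 4-methoxybenzyl ether | CC(C)=CCC/C(C)=C/COCc1ccc(OC)cc1 | intermediate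
5 | ethyl pyruvate | CCOC(=O)C(C)=O | starting material
6 | ethyl (2R,3R,6E)-2-hydroxy-8-[(4-methoxybenzyl)oxy]-2,6-dimethyl-3-(prop-1-en-2-yl)oct-6-enoate | CCOC(=O)[C@](C)(O)[C@H](CC/C(C)=C/COCc1ccc(OC)cc1)C(C)=C | intermediate
7 | triethylsilyl trifluoromethanesulfonate | CC[Si](CC)(CC)OS(=O)(=O)C(F)(F)F | starting material
8 | ethyl (2R,3R,6E)-8-[(4-methoxybenzyl)oxy]-2,6-dimethyl-3-(prop-1-en-2-yl)-2-[(triethylsilyl)oxy]oct-6-enoate | CCOC(=O)[C@](C)(O[Si](CC)(CC)CC)[C@H](CC/C(C)=C/COCc1ccc(OC)cc1)C(C)=C | intermediate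
9 | (2R,3R,6E)-8-[(4-methoxybenzyl)oxy]-2,6-dimethyl-3-(prop-1-en-2-yl)-2-[(triethylsilyl)oxy]oct-6-enal | O=C[C@](C)(O[Si](CC)(CC)CC)[C@H](CC/C(C)=C/COCc1ccc(OC)cc1)C(C)=C | intermediate
10 | ethyl tiglate, ethyl (2E)-2-methylbut-2-enoate | CCOC(=O)/C(C)=C/C | starting material
11 | tert-butyldimethylsilyl chloride | CC(C)(C)[Si](C)(C)Cl | starting material
12 | lithium dienolate of ethyl tiglate | C=CC(C)=C(OCC)[O-].[Li+] | intermediate
13 | tert-butyl[(1-ethoxy-2-methylbuta-1,3-dien-1-yl)oxy]dimethylsilane (mixture of ketene acetal geometric isomers) | C=CC(C)=C(OCC)O[Si](C)(C)C(C)(C)C | intermediate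
14 | ethyl (2E,5S,6R,7R,10E)-5-hydroxy-12-[(4-methoxybenzyl)oxy]-2,6,10-trimethyl-7-(prop-1-en-2-yl)-6-[(triethylsilyl)oxy]dodeca-2,10-dienoate | CCOC(=O)/C(C)=C/C[C@H](O)[C@](C)(O[Si](CC)(CC)CC)[C@H](CC/C(C)=C/COCc1ccc(OC)cc1)C(C)=C | intermediate
15 | N,O-dimethylhydroxylamine hydrochloride | CNOC.Cl | starting material
16 | methylmagnesium chloride | C[Mg]Cl | starting material
17 | (2E,5S,6R,7R,10E)-5-hydroxy-N-methoxy-12-[(4-methoxybenzyl)oxy]-N,2,6,10-tetramethyl-7-(prop-1-en-2-yl)-6-[(triethylsilyl)oxy]dodeca-2,10-dienamide (Weinreb amide) | CON(C)C(=O)/C(C)=C/C[C@H](O)[C@](C)(O[Si](CC)(CC)CC)[C@H](CC/C(C)=C/COCc1ccc(OC)cc1)C(C)=C | intermediate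
18 | (3E,6S,7R,8R,11E)-6-hydroxy-13-[(4-methoxybenzyl)oxy]-3,7,11-trimethyl-8-(prop-1-en-2-yl)-7-[(triethylsilyl)oxy]trideca-3,11-dien-2-one | CC(=O)/C(C)=C/C[C@H](O)[C@](C)(O[Si](CC)(CC)CC)[C@H](CC/C(C)=C/COCc1ccc(OC)cc1)C(C)=C | intermediate
19 | trimethylsilyl trifluoromethanesulfonate | C[Si](C)(C)OS(=O)(=O)C(F)(F)F | starting material
20 | (3E,6S,7R,8R,11E)-13-[(4-methoxybenzyl)oxy]-3,7,11-trimethyl-8-(prop-1-en-2-yl)-7-[(triethylsilyl)oxy]-2,6-bis[(trimethylsilyl)oxy]trideca-1,3,11-triene | C=C(O[Si](C)(C)C)/C(C)=C/C[C@H](O[Si](C)(C)C)[C@](C)(O[Si](CC)(CC)CC)[C@H](CC/C(C)=C/COCc1ccc(OC)cc1)C(C)=C | intermediate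
21 | trans-fused cycloadduct: 15-O-PMB 3,7β-bis(trimethylsilyloxy)-8β-(triethylsilyloxy)-19-norlabda-3,13E-diene (5α-H, 9β side chain, 10β-CH3) | C[Si](C)(C)O[C@H]1C[C@H]2C(C)=C(O[Si](C)(C)C)CC[C@]2(C)[C@@H](CC/C(C)=C/COCc3ccc(OC)cc3)[C@@]1(C)O[Si](CC)(CC)CC | intermediate
22 | methyllithium | [Li]C | starting material
23 | iodomethane | CI | starting material
24 | lithium C3–C4 enolate of the 19-nor-3-ketone (silyl ethers at O7 and O8 intact) | C[Si](C)(C)O[C@H]1C[C@H]2C(C)=C([O-])CC[C@]2(C)[C@@H](CC/C(C)=C/COCc3ccc(OC)cc3)[C@@]1(C)O[Si](CC)(CC)CC.[Li+] | intermediate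
25 | 15-O-PMB 7β-(trimethylsilyloxy)-8β-(triethylsilyloxy)labd-13E-en-3-one | C[Si](C)(C)O[C@H]1C[C@H]2C(C)(C)C(=O)CC[C@]2(C)[C@@H](CC/C(C)=C/COCc3ccc(OC)cc3)[C@@]1(C)O[Si](CC)(CC)CC | intermediate
26 | 15-[(4-methoxybenzyl)oxy]-7β,8β-dihydroxylabd-13E-en-3-one | O[C@H]1C[C@H]2C(C)(C)C(=O)CC[C@]2(C)[C@@H](CC/C(C)=C/COCc3ccc(OC)cc3)[C@@]1(C)O | intermediate
27 | hydrazine hydrate | NN.O | starting material
28 | C3 hydrazone of 26 | O[C@H]1C[C@H]2C(C)(C)C(=NN)CC[C@]2(C)[C@@H](CC/C(C)=C/COCc3ccc(OC)cc3)[C@@]1(C)O | intermediate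
29 | 15-[(4-methoxybenzyl)oxy]labd-13E-ene-7β,8β-diol | O[C@H]1C[C@H]2C(C)(C)CCC[C@]2(C)[C@@H](CC/C(C)=C/COCc3ccc(OC)cc3)[C@@]1(C)O | intermediate
30 | acetic anhydride | CC(=O)OC(C)=O | starting material
31 | 7β-acetoxy-15-[(4-methoxybenzyl)oxy]labd-13E-en-8β-ol | CC(=O)O[C@H]1C[C@H]2C(C)(C)CCC[C@]2(C)[C@@H](CC/C(C)=C/COCc3ccc(OC)cc3)[C@@]1(C)O | intermediate
32 | (5S,7S,8R,9R,10S)-7β-acetoxylabd-13E-ene-8β,15-diol, CNP0499846.1 | CC(=O)O[C@H]1C[C@H]2C(C)(C)CCC[C@]2(C)[C@@H](CC/C(C)=C/CO)[C@@]1(C)O | target

Total step count: 13. Longest linear sequence: 12 steps (steps 1–4 and 6–13; step 5 prepares reagent 13).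

Steps most likely to fail

Step 9 (key step). The unactivated 1,1-disubstituted alkene may cyclise so slowly that protodesilylation of the dienol ether and leakage through a boat-like, cis-fused transition state compete during the long heating. The fallback sets out again from triene 20 and replaces the thermal pericyclic closure by a metal-templated [4+2] cycloaddition with a cationic monovalent-rhodium catalyst ([RhCl(C8H14)2]2 with P[OCH(CF3)2]3, or [Rh(C8H12)(C10H8)]SbF6, THF or CH2Cl2, 25–60 °C). This should run through a rhodacycle at a temperature where the silyl dienol ether is stable. It comes back to the route at adduct 21 and makes no compound outside the list (F0).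

Step 2. Turnover of the copper chelate may be poor with the hindered trisubstituted alkene, and C9 control is lost if hydrogen is also taken from the other methyl group through the competing ene transition state. The fallback moves from catalyst control to auxiliary control and sets out from ether 4. (1S,2R,5S)-8-Phenylmenthol is esterified with pyruvic acid (DCC, 4-(dimethylamino)pyridine) to (1S,2R,5S)-8-phenylmenthyl pyruvate F1. Its ene reaction with 4 under stoichiometric SnCl4 (CH2Cl2, −78 °C, short reaction time), in which the phenyl group is expected to shield the Si face of the chelated keto ester, should give the 8-phenylmenthyl (2R,3R)-hydroxy ester F2. Silylation (Et3SiOTf, 2,6-lutidine) would give the triethylsilyl ether F3, and i-Bu2AlH reduction (CH2Cl2, −78 °C) comes back to the route at aldehyde 9 with recovery of the auxiliary alcohol.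

Step 11. Hydrazone formation at the hindered C3 ketone may stay incomplete, and the allylic ether may isomerise or degrade during prolonged heating in KOH. The fallback sets out from keto diol 26 and uses a hydride reduction of a sulfonylhydrazone: condensation with TsNHNH2 (EtOH, cat. AcOH, 70 °C) gives the tosylhydrazone F4. Catecholborane (CHCl3, 0 °C → rt), then NaOAc·3H2O at reflux, should deliver the methylene compound through the diazene and comes back to the route at diol 29.

Further compounds
F0 | step 9 | none | none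
F1 | step 2 | (1S,2R,5S)-5-methyl-2-(2-phenylpropan-2-yl)cyclohexyl 2-oxopropanoate (8-phenylmenthyl pyruvate) | CC(C)(c1ccccc1)[C@H]1CC[C@H](C)C[C@@H]1OC(=O)C(C)=O
F2 | step 2 | (1S,2R,5S)-8-phenylmenthyl (2R,3R,6E)-2-hydroxy-8-[(4-methoxybenzyl)oxy]-2,6-dimethyl-3-(prop-1-en-2-yl)oct-6-enoate | CC(C)(c1ccccc1)[C@H]1CC[C@H](C)C[C@@H]1OC(=O)[C@](C)(O)[C@H](CC/C(C)=C/COCc2ccc(OC)cc2)C(C)=C
F3 | step 2 | (1S,2R,5S)-8-phenylmenthyl (2R,3R,6E)-8-[(4-methoxybenzyl)oxy]-2,6-dimethyl-3-(prop-1-en-2-yl)-2-[(triethylsilyl)oxy]oct-6-enoate | CC(C)(c1ccccc1)[C@H]1CC[C@H](C)C[C@@H]1OC(=O)[C@](C)(O[Si](CC)(CC)CC)[C@H](CC/C(C)=C/COCc2ccc(OC)cc2)C(C)=C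
F4 | step 11 | C3 4-methylbenzenesulfonylhydrazone of 26 | O[C@H]1C[C@H]2C(C)(C)C(=NNS(=O)(=O)c4ccc(C)cc4)CC[C@]2(C)[C@@H](CC/C(C)=C/COCc3ccc(OC)cc3)[C@@]1(C)O
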